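**Retrosynthetic overview**
- The target comes from the 14-hydroxy isopropenyl macrolide by olefin hydrogenation and acetylation.
- Both rings are closed in one flask, in the biosynthetic order: first the 14-membered carbocycle through the C1–C2 bond (the bond made by the cembrane cyclase), by a Lewis-acid carbonyl-ene attack of the isopropylidene terminus on the aldehyde of an open γ-hydroxybutenolide; then the butenolide, by C2-OH/C18-acid lactonisation.
- The acyclic γ-hydroxybutenolide comes from singlet-oxygen oxidation with decarboxylation of a furan-2-carboxylic acid; the C5–C6 bond comes from C-acylation of the lateral dianion of a 3-methylfuroic acid.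
- The C11–C12 bond and the C12 carbinol come from chelation-controlled addition of an (E)-alkenyllithium to the acetone/enal aldol (C14 set by catalysis); C8 comes from a chiral 3-methylglutarate half-ester.

Locants are cembrane locants: C1 = CH(i-Pr), C2 = lactone O–CH, C3=C4, C18 = lactone C=O on C4, C5, C6 = ketone, C8 = CH(CH3), C10=C11, C12 = C(OH)CH3, C13, C14 = CH(OAc). The target is (1R,2R,8S,10E,12S,14S).

Assumption: the (S)-ligand in step 1 is taken as the enantiomer that adds to the Si face of 1; if the sense is the reverse, its mirror image is used.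

**Route**

Step 1
Reactants: 1 3-methylbut-2-enal; 2 2-methoxypropene
Product: 4 (S)-4-hydroxy-6-methylhept-5-en-2-one, via methyl enol ether adduct 3 (not isolated)
Conditions: Ti(OiPr)4 (5 mol %), (S)-2'-[(3-bromo-5-tert-butyl-2-hydroxybenzylidene)amino]-1,1'-binaphthalen-2-ol (5 mol %), 3,5-di-tert-butylsalicylic acid (5 mol %), 2 as solvent, 0 °C; then 2 M HCl, Et2O, 0 °C
Reagents that add atoms: water, O
Why: Catalytic enantioselective Mukaiyama-type aldol (ene-like addition of the enol ether to the aldehyde bound to the chiral tetravalent titanium complex) followed by enol ether hydrolysis, the catalyst directing attack to the Si face of 1 so that the C14 carbinol is S.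

Step 2
Reactants: 5 (R)-5-methoxy-3-methyl-5-oxopentanoic acid (methyl hydrogen (R)-3-methylglutarate)
Product: 7 (R)-4-methyloxan-2-one, via hydroxy ester 6 (not isolated)
Conditions: BH3·SMe2 (1.2 equiv), THF, 0 °C to rt; MeOH quench; then TsOH (5 mol %), CH2Cl2, rt
Reagents that add atoms: none
Why: Chemoselective borane reduction of the carboxylic acid beside the methyl ester, then acid-catalysed lactonisation; the C8 stereocentre comes from the chiral pool and is not touched.

Step 3
Reactants: 7 (R)-4-methyloxan-2-one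
Product: 8 (4R)-4-methyloxan-2-ol (anomers)
Conditions: i-Bu2AlH (1.1 equiv), CH2Cl2, −78 °C
Reagents that add atoms: none
Why: Partial hydride reduction of a δ-lactone stops at the lactol because the tetrahedral aluminate is stable at −78 °C.

Step 4
Reactants: 8 (4R)-4-methyloxan-2-ol
Product: 10 (3S,5E)-6-iodo-3-methylhex-5-en-1-ol, via open-chain hydroxy aldehyde tautomer 9 (not isolated)
Conditions: CrCl2 (6 equiv), CHI3 (2 equiv), THF–1,4-dioxane 1:6, 0 °C to rt
Reagents that add atoms: iodoform, IC(I)I
Why: Takai olefination of the aldehyde in equilibrium with the lactol gives the (E)-vinyl iodide through the geminal dichromium reagent, the free hydroxyl being tolerated (the CIP descriptor at C8 changes to S without any change in space).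

Step 5
Reactants: 10 (3S,5E)-6-iodo-3-methylhex-5-en-1-ol; 4 (S)-4-hydroxy-6-methylhept-5-en-2-one
Product: 13 (3S,5E,7S,9S)-3,7,11-trimethyldodeca-5,10-diene-1,7,9-triol, via lithium alkoxide alkenyllithium 11 (not isolated), via chloromagnesium aldolate 12 (not isolated)
Conditions: 10, t-BuLi (3.1 equiv), Et2O, −78 °C; 4 (1.5 equiv), t-BuMgCl (1.5 equiv), THF, −78 °C; combine, −78 to −40 °C; aq. NH4Cl
Reagents that add atoms: none
Why: Iodine–lithium exchange gives a configurationally stable (E)-alkenyllithium that adds to the methyl ketone held in a six-membered magnesium chelate with the C14 alkoxide (1,3-chelation-controlled 1,2-addition); axial attack on the half-chair with the C14 substituent equatorial gives the 12,14-anti diol, i.e. 12S.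

Step 6
Reactants: 13 (3S,5E,7S,9S)-3,7,11-trimethyldodeca-5,10-diene-1,7,9-triol
Product: 15 (3S,5E,7S,9S)-7,9-dihydroxy-3,7,11-trimethyldodeca-5,10-dienoic acid, via aldehyde 14 (not isolated)
Conditions: TEMPO (0.2 equiv), PhI(OAc)2 (2.2 equiv), MeCN–H2O 1:1, 0 °C to rt
Reagents that add atoms: water, O
Why: Oxoammonium (TEMPO) oxidation in aqueous acetonitrile takes the unhindered primary alcohol through the aldehyde hydrate to the acid, while the hindered secondary allylic and the tertiary alcohols react far more slowly.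

Step 7
Reactants: 15 (3S,5E,7S,9S)-7,9-dihydroxy-3,7,11-trimethyldodeca-5,10-dienoic acid; 16 3-methylfuran-2-carboxylic acid
Product: 19 3-[(4S,6E,8S,10S)-8,10-dihydroxy-4,8,12-trimethyl-2-oxotrideca-6,11-dien-1-yl]furan-2-carboxylic acid, via acyl imidazolide 17 (not isolated), via dilithio furoate dianion 18 (not isolated)
Conditions: 15, 1,1'-carbonyldiimidazole (1.05 equiv), THF, rt, 1 h; 16 (5.5 equiv), LiN(i-Pr)2 (11 equiv), THF, −78 °C; add the solution of 17, −78 to −30 °C; 1 M HCl to pH 3
Reagents that add atoms: none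
Why: C-acylation of the lateral (ortho-toluate-type) dianion of 16 by the acyl imidazolide gives the ketone directly, because the doubly activated C5 methylene of the product is deprotonated in the flask and blocks a second addition (the excess dianion also absorbs the two hydroxyl protons).

Step 8
Reactants: 19 3-[(4S,6E,8S,10S)-8,10-dihydroxy-4,8,12-trimethyl-2-oxotrideca-6,11-dien-1-yl]furan-2-carboxylic acid
Product: 21 3-[(4S,6E,8S,10S)-8,10-dihydroxy-4,8,12-trimethyl-2-oxotrideca-6,11-dien-1-yl]-5-hydroxyfuran-2(5H)-one (C2 epimers), via furan endoperoxide 20 (not isolated)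
Conditions: O2, rose bengal (1 mol %), visible light, MeOH, −40 °C, stopped when 19 is consumed; then rt
Reagents that add atoms: oxygen, O=O
Why: Dye-sensitised [4+2] addition of singlet oxygen to the furan and decarboxylative fragmentation of the 2-carboxy endoperoxide put the lactone carbonyl on the carbon that carried CO2H, so the α-substituted γ-hydroxybutenolide forms regiospecifically; the furan diene is expected to react faster than the hydroxyl-bearing trisubstituted olefin (Schenck ene), though by a modest margin.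

Step 9
Reactants: 21 3-[(4S,6E,8S,10S)-8,10-dihydroxy-4,8,12-trimethyl-2-oxotrideca-6,11-dien-1-yl]-5-hydroxyfuran-2(5H)-one
Product: 24 (1R,2R,8S,10E,12S,14S)-12,14-dihydroxy-6-oxocembra-3,10,15-trien-18,2-olide, via open-chain oxo-enoic acid tautomer 22 (not isolated), via macrocyclic seco hydroxy acid 23 (not isolated)
Conditions: Me2AlCl (6 equiv), CH2Cl2, 21 added by syringe pump over 10 h (final 0.5 mM), −78 to −20 °C; then 1 M HCl, rt
Reagents that add atoms: none
Why: Proposed new method: Me2AlCl deprotonates the pseudo-acid and opens it to the aluminium (Z)-4-oxo-2-enoate 22, whose Lewis-acid-activated aldehyde C2 is attacked by C1 of the isopropylidene olefin in an intramolecular carbonyl-ene (Prins-type) reaction with hydrogen transfer from a C15 methyl to oxygen, and the cis-γ-hydroxy acid 23 lactonises on acidic work-up (closest known types: alkylaluminium-chloride-promoted ene macrocyclisations of unsaturated aldehydes to 14-membered homoallylic alcohols, and allyl-metal additions to γ-hydroxybutenolides through their open aldehyde form); C1 (R) is expected from addition anti to the bulky C14 aluminium alkoxide in the conformer with H14 eclipsing C1=C15 (A(1,3) strain with the cis methyl, Kishi-type anti-to-oxygen selectivity), and C2 (R) from a chair-like six-centre transition state with the enoate substituent of the aldehyde away from C15 and H2 between C14 and C15 (1,2-syn).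

Step 10
Reactants: 24 (1R,2R,8S,10E,12S,14S)-12,14-dihydroxy-6-oxocembra-3,10,15-trien-18,2-olide
Product: 25 (1R,2R,8S,10E,12S,14S)-12,14-dihydroxy-6-oxocembra-3,10-dien-18,2-olide
Conditions: RhCl(PPh3)3 (10 mol %), H2 (1 atm), benzene, rt
Reagents that add atoms: none
Why: Homogeneous hydrogenation with RhCl(PPh3)3 reduces the 1,1-disubstituted isopropenyl group much faster than the trans-disubstituted C10=C11 bond next to the quaternary carbinol and does not touch the conjugated trisubstituted butenolide; no stereocentre is formed.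

Step 11
Reactants: 25 (1R,2R,8S,10E,12S,14S)-12,14-dihydroxy-6-oxocembra-3,10-dien-18,2-olide
Product: 26 (1R,2R,8S,10E,12S,14S)-14-acetoxy-12-hydroxy-6-oxocembra-3,10-dien-18,2-olide (CNP0200490.2)
Conditions: Ac2O (1.5 equiv), pyridine, DMAP (0.1 equiv), CH2Cl2, 0 °C to rt
Reagents that add atoms: acetic anhydride, CC(=O)OC(C)=O
Why: DMAP-catalysed acylation esterifies the secondary C14 alcohol, while the tertiary allylic C12 alcohol is too hindered to react at this temperature.

**Compound list**

1 | 3-methylbut-2-enal | CC(C)=CC=O | starting material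
2 | 2-methoxypropene | COC(C)=C | starting material
3 | (S)-2-methoxy-6-methylhepta-1,5-dien-4-ol | COC(=C)C[C@H](O)C=C(C)C | intermediate
4 | (S)-4-hydroxy-6-methylhept-5-en-2-one | CC(=O)C[C@H](O)C=C(C)C | intermediate
5 | (R)-5-methoxy-3-methyl-5-oxopentanoic acid | COC(=O)C[C@H](C)CC(O)=O | starting material
6 | methyl (R)-5-hydroxy-3-methylpentanoate | COC(=O)C[C@H](C)CCO | intermediate
7 | (R)-4-methyloxan-2-one | O=C1C[C@H](C)CCO1 | intermediate
8 | (4R)-4-methyloxan-2-ol | OC1C[C@H](C)CCO1 | intermediate
9 | (R)-5-hydroxy-3-methylpentanal | O=CC[C@H](C)CCO | intermediate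
10 | (3S,5E)-6-iodo-3-methylhex-5-en-1-ol | I/C=C/C[C@H](C)CCO | intermediate
11 | lithium (3S,5E)-6-lithio-3-methylhex-5-en-1-olate | [Li]/C=C/C[C@H](C)CCO[Li] | intermediate
12 | chloromagnesium (S)-6-methyl-2-oxohept-5-en-4-olate | CC(=O)C[C@H](O[Mg]Cl)C=C(C)C | intermediate
13 | (3S,5E,7S,9S)-3,7,11-trimethyldodeca-5,10-diene-1,7,9-triol | CC(C)=C[C@@H](O)C[C@](C)(O)/C=C/C[C@H](C)CCO | intermediate
14 | (3S,5E,7S,9S)-7,9-dihydroxy-3,7,11-trimethyldodeca-5,10-dienal | CC(C)=C[C@@H](O)C[C@](C)(O)/C=C/C[C@H](C)CC=O | intermediate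
15 | (3S,5E,7S,9S)-7,9-dihydroxy-3,7,11-trimethyldodeca-5,10-dienoic acid | CC(C)=C[C@@H](O)C[C@](C)(O)/C=C/C[C@H](C)CC(O)=O | intermediate
16 | 3-methylfuran-2-carboxylic acid | Cc1ccoc1C(O)=O | starting material
17 | 1-[(3S,5E,7S,9S)-7,9-dihydroxy-3,7,11-trimethyldodeca-5,10-dienoyl]imidazole | CC(C)=C[C@@H](O)C[C@](C)(O)/C=C/C[C@H](C)CC(=O)n1ccnc1 | intermediate
18 | lithium 3-(lithiomethyl)furan-2-carboxylate | [Li]Cc1ccoc1C(=O)O[Li] | intermediate
19 | 3-[(4S,6E,8S,10S)-8,10-dihydroxy-4,8,12-trimethyl-2-oxotrideca-6,11-dien-1-yl]furan-2-carboxylic acid | CC(C)=C[C@@H](O)C[C@](C)(O)/C=C/C[C@H](C)CC(=O)Cc1ccoc1C(O)=O | intermediate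
20 | 2,5-endoperoxide of 19 (2,3,7-trioxabicyclo[2.2.1]hept-5-ene-1-carboxylic acid carrying the side chain at C6) | CC(C)=C[C@@H](O)C[C@](C)(O)/C=C/C[C@H](C)CC(=O)CC1=CC2OOC1(C(O)=O)O2 | intermediate
21 | 3-[(4S,6E,8S,10S)-8,10-dihydroxy-4,8,12-trimethyl-2-oxotrideca-6,11-dien-1-yl]-5-hydroxyfuran-2(5H)-one | CC(C)=C[C@@H](O)C[C@](C)(O)/C=C/C[C@H](C)CC(=O)CC1=CC(O)OC1=O | intermediate
22 | (2Z,6S,8E,10S,12S)-10,12-dihydroxy-6,10,14-trimethyl-4-oxo-2-(2-oxoethylidene)pentadeca-8,13-dienoic acid (formed as its aluminium carboxylate) | CC(C)=C[C@@H](O)C[C@](C)(O)/C=C/C[C@H](C)CC(=O)C/C(C(O)=O)=C/C=O | intermediate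
23 | (1R,2R,3Z,8S,10E,12S,14S)-2,12,14-trihydroxy-6-oxocembra-3,10,15-trien-18-oic acid | O[C@H]1C[C@](C)(O)/C=C/C[C@H](C)CC(=O)C/C(C(O)=O)=C/[C@@H](O)[C@@H]1C(C)=C | intermediate
24 | (1R,2R,8S,10E,12S,14S)-12,14-dihydroxy-6-oxocembra-3,10,15-trien-18,2-olide | O[C@H]1C[C@](C)(O)/C=C/C[C@H](C)CC(=O)CC2=C[C@@H](OC2=O)[C@@H]1C(C)=C | intermediate
25 | (1R,2R,8S,10E,12S,14S)-12,14-dihydroxy-6-oxocembra-3,10-dien-18,2-olide | O[C@H]1C[C@](C)(O)/C=C/C[C@H](C)CC(=O)CC2=C[C@@H](OC2=O)[C@@H]1C(C)C | intermediate
26 | (1R,2R,8S,10E,12S,14S)-14-acetoxy-12-hydroxy-6-oxocembra-3,10-dien-18,2-olide | CC(=O)O[C@H]1C[C@](C)(O)/C=C/C[C@H](C)CC(=O)CC2=C[C@@H](OC2=O)[C@@H]1C(C)C | target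

**Step count and risks**

Total steps: 11. Longest linear sequence: 10 (steps 2 to 11, from 5).

Most likely to fail, in this order:

Step 9 (key macrocyclisation). The risks are: the acidic C5 methylene of the open keto-enal may enolise; oligomers may form instead of the 14-membered ring; and the C14 aluminium alkoxide may direct the aldehyde to its own face instead of shielding it, which would give the C1/C2 epimeric pair. The fallback sets out from 21 and returns at 26. Acetylation of 21 (Ac2O, pyridine, DMAP) gives 5-acetoxy-3-[(4S,6E,8S,10S)-10-acetoxy-8-hydroxy-4,8,12-trimethyl-2-oxotrideca-6,11-dien-1-yl]furan-2(5H)-one F1. EtAlCl2 in CH2Cl2 at −78 °C under high dilution ionises the anomeric acetate to the butenolide-stabilised C2 cation, which the C1=C15 olefin traps in a cation–olefin macrocyclisation (now anti to a non-coordinating 14-acetate), with loss of a methyl proton. This gives (1R,2R,8S,10E,12S,14S)-14-acetoxy-12-hydroxy-6-oxocembra-3,10,15-trien-18,2-olide F2. Hydrogenation with RhCl(PPh3)3 and H2 then gives 26.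

Step 5 (fragment union). The risks are enolisation of the methyl ketone, (Z)-iodide carried over from step 4, and only moderate 1,3-induction at C12. The fallback sets out from 8 and returns at 13. Homologation of 8 with dimethyl (1-diazo-2-oxopropyl)phosphonate and K2CO3 in MeOH gives (S)-3-methylhex-5-yn-1-ol F3. Its dilithio derivative (n-BuLi, 2 equiv), transmetalated with CeCl3, adds to the chelated ketone 12 to give (3S,7S,9S)-3,7,11-trimethyldodec-10-en-5-yne-1,7,9-triol F4; the C12 epimers are separated here. Directed trans-hydroalumination with NaAlH2(OCH2CH2OMe)2 gives only the (E)-allylic alcohol 13.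

Step 7 (dianion acylation on an unprotected diol). The risks are ring lithiation instead of lateral lithiation, and O-acylation. The fallback sets out from 15 and returns at 19. EDC, DMAP and EtSH give S-ethyl (3S,5E,7S,9S)-7,9-dihydroxy-3,7,11-trimethyldodeca-5,10-dienethioate F5. Fukuyama coupling (PdCl2(PPh3)2, 5 mol %) with {[2-(methoxycarbonyl)furan-3-yl]methyl}zinc bromide F6 (Zn dust on commercial methyl 3-(bromomethyl)furan-2-carboxylate) gives methyl 3-[(4S,6E,8S,10S)-8,10-dihydroxy-4,8,12-trimethyl-2-oxotrideca-6,11-dien-1-yl]furan-2-carboxylate F7. LiOH in THF–H2O then gives 19.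

**Further compounds**

F1 | step 9 | 5-acetoxy-3-[(4S,6E,8S,10S)-10-acetoxy-8-hydroxy-4,8,12-trimethyl-2-oxotrideca-6,11-dien-1-yl]furan-2(5H)-one | CC(C)=C[C@@H](OC(C)=O)C[C@](C)(O)/C=C/C[C@H](C)CC(=O)CC1=CC(OC(C)=O)OC1=O
F2 | step 9 | (1R,2R,8S,10E,12S,14S)-14-acetoxy-12-hydroxy-6-oxocembra-3,10,15-trien-18,2-olide | CC(=O)O[C@H]1C[C@](C)(O)/C=C/C[C@H](C)CC(=O)CC2=C[C@@H](OC2=O)[C@@H]1C(C)=C
F3 | step 5 | (S)-3-methylhex-5-yn-1-ol | C#CC[C@H](C)CCO
F4 | step 5 | (3S,7S,9S)-3,7,11-trimethyldodec-10-en-5-yne-1,7,9-triol | CC(C)=C[C@@H](O)C[C@](C)(O)C#CC[C@H](C)CCO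
F5 | step 7 | S-ethyl (3S,5E,7S,9S)-7,9-dihydroxy-3,7,11-trimethyldodeca-5,10-dienethioate | CC(C)=C[C@@H](O)C[C@](C)(O)/C=C/C[C@H](C)CC(=O)SCC
F6 | step 7 | {[2-(methoxycarbonyl)furan-3-yl]methyl}zinc bromide | COC(=O)c1occc1C[Zn]Br
F7 | step 7 | methyl 3-[(4S,6E,8S,10S)-8,10-dihydroxy-4,8,12-trimethyl-2-oxotrideca-6,11-dien-1-yl]furan-2-carboxylate | CC(C)=C[C@@H](O)C[C@](C)(O)/C=C/C[C@H](C)CC(=O)Cc1ccoc1C(=O)OC
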